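## Retrosynthetic overview

1. The target, the (3R)-isoflavanone, comes from its tris-MOM ether 29 by a non-basic deprotection. The C3–H stereocentre of 29 is set by stereoconvergent Pd-catalysed decarboxylative protonation of the racemic C3-quaternary allyl β-keto ester 27.
2. Ring C of 27 is closed last, in one operation, from two fragments of similar size: ester enolate of 13 (ring B, the chromene ring, C2, C3, O1) and aroyl fluoride 23 (ring A and C4). C3–C4 forms by C-acylation at the fully substituted C3, then O1–C8a by fluoride-relayed SNAr.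
3. Enabling feature: C8a of ring A is ortho to the C4 carbonyl and meta to O5 and O7, so a C8a–F is SNAr-activated and not donor-deactivated. C3 is the α-carbon of the aryl ketone and can carry a temporary allyl ester that makes it an enolate carbon and is later expelled as CO2.
4. Fragment 13: the chromene pyran ring is formed first (2,4-dihydroxybenzaldehyde and prenal), then aryl-shift homologation with allyl diazoacetate, reduction and silylation.
5. Fragment 23: 5-fluororesorcinol by formylation, MOM protection, oxidation and conversion to the acyl fluoride.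

Key step: step 11

Remark on the chemistry: compounds 11, 13 and 24–27 are racemic. The (S)-ligand in step 12 is assumed, by analogy with related 3-aryl-chroman-4-one allyl esters, to give the (3R)-ketone; should analysis show the opposite sense, the (R)-ligand is used in the same step.

## Route

Step 1
Reactants: 1 β-resorcylaldehyde (2,4-dihydroxybenzaldehyde); 2 prenal (3-methylbut-2-enal)
Product: 4 chromene aldehyde (5-hydroxy-2,2-dimethyl-2H-chromene-6-carbaldehyde), via ortho-quinone methide 3 (not isolated)
Conditions: Ca(OH)2, MeOH, rt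
Reagents that add atoms: prenal 2, CC(C)=CC=O
Why: Base-mediated chromenylation (C-alkylation at the carbon between the two oxygens, dehydration to ortho-quinone methide 3, 6π-oxa-electrocyclisation); the 2-OH is hydrogen-bonded to the aldehyde, so only the 4-OH should close the pyran ring, giving the angular 5-hydroxy-6-formyl chromene.

Step 2
Reactants: 4 chromene aldehyde; 5 chloromethyl methyl ether (MOMCl)
Product: 6 MOM aldehyde (5-(methoxymethoxy)-2,2-dimethyl-2H-chromene-6-carbaldehyde)
Conditions: MOMCl, i-Pr2NEt, CH2Cl2, 0 °C → 40 °C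
Reagents that add atoms: chloromethyl methyl ether 5, COCCl
Why: O-Alkylation of the phenol with the reactive α-chloro ether (MOM ether formation); aldehyde and chromene are inert to the amine base.

Step 3
Reactants: 7 glycine allyl ester p-toluenesulfonate; 8 sodium nitrite
Product: 9 allyl diazoacetate
Conditions: NaNO2, CH2Cl2/H2O, 0 °C
Reagents that add atoms: sodium nitrite 8, [Na+].[O-]N=O
Why: Diazotisation of the α-amino ester salt and loss of the α-proton should give the stabilised diazo ester, extracted into CH2Cl2 as it forms and used as a solution.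

Step 4
Reactants: 6 MOM aldehyde; 9 allyl diazoacetate
Product: 10 enol ester (allyl (Z)-3-hydroxy-2-[5-(methoxymethoxy)-2,2-dimethyl-2H-chromen-6-yl]prop-2-enoate, the enol form of the α-formyl ester)
Conditions: HBF4·OEt2 (10 mol%), CH2Cl2, –78 °C; Et3N quench at –78 °C
Reagents that add atoms: allyl diazoacetate 9, C=CCOC(=O)C=[N+]=[N-]
Why: Acid-catalysed aldehyde–diazoacetate homologation with 1,2-aryl shift and loss of N2 (the aryl-migration counterpart of the Roskamp reaction), favoured by the electron-rich 2,4-dioxygenated aryl group; catalytic acid at –78 °C should spare the MOM ether and the chromene.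

Step 5
Reactants: 10 enol ester
Product: 11 hydroxy ester (rac-allyl 3-hydroxy-2-[5-(methoxymethoxy)-2,2-dimethyl-2H-chromen-6-yl]propanoate)
Conditions: NaBH4, THF/allyl alcohol, –20 °C → 0 °C
Reagents that add atoms: none
Why: Borohydride reduction of the aldehyde tautomer of the α-formyl ester (classical tropic ester synthesis); allyl alcohol as co-solvent makes transesterification degenerate, and the α-stereocentre is formed racemic on purpose because it is erased later.

Step 6
Reactants: 11 hydroxy ester; 12 chlorotriethylsilane
Product: 13 silyl ether (rac-allyl 2-[5-(methoxymethoxy)-2,2-dimethyl-2H-chromen-6-yl]-3-(triethylsilyloxy)propanoate)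
Conditions: Et3SiCl, imidazole, CH2Cl2, 0 °C
Reagents that add atoms: chlorotriethylsilane 12, CC[Si](Cl)(CC)CC
Why: Standard silylation of the primary alcohol; the triethylsilyl ether keeps O1 silent toward amide base and acyl fluoride but is cleaved by fluoride in step 11.

Step 7
Reactants: 14 5-fluororesorcinol (5-fluorobenzene-1,3-diol); 15 N,N-dimethylformamide; 16 water
Product: 18 fluoro aldehyde (2-fluoro-4,6-dihydroxybenzaldehyde), via aryl iminium salt 17 (not isolated)
Conditions: POCl3, DMF, MeCN, 0 °C → rt; then H2O, 50 °C
Reagents that add atoms: N,N-dimethylformamide 15, CN(C)C=O; water 16, O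
Why: Vilsmeier–Haack formylation at the position ortho to one OH and para to the other (as for resorcinol itself), the position between the two OH groups being shielded; hydrolysis of iminium salt 17 gives the aldehyde.

Step 8
Reactants: 18 fluoro aldehyde; 5 chloromethyl methyl ether
Product: 19 bis-MOM aldehyde (2-fluoro-4,6-bis(methoxymethoxy)benzaldehyde)
Conditions: MOMCl (2.5 equiv), i-Pr2NEt, CH2Cl2, 0 °C → rt
Reagents that add atoms: chloromethyl methyl ether 5, COCCl
Why: Double MOM ether formation under amine base; the aryl fluoride is not displaced by chloride or amine under these conditions.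

Step 9
Reactants: 19 bis-MOM aldehyde; 20 sodium chlorite
Product: 21 acid (2-fluoro-4,6-bis(methoxymethoxy)benzoic acid)
Conditions: NaClO2, NaH2PO4, 2-methyl-2-butene, t-BuOH/H2O, rt
Reagents that add atoms: sodium chlorite 20, [Na+].[O-]Cl=O
Why: Pinnick oxidation; the buffered medium preserves the MOM ethers and the alkene scavenger protects the electron-rich ring from chlorination.

Step 10
Reactants: 21 acid; 22 cyanuric fluoride
Product: 23 aroyl fluoride (2-fluoro-4,6-bis(methoxymethoxy)benzoyl fluoride)
Conditions: cyanuric fluoride, pyridine, CH2Cl2, –10 °C → rt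
Reagents that add atoms: cyanuric fluoride 22, Fc1nc(F)nc(F)n1
Why: Deoxyfluorination of the acid to the acyl fluoride under non-acidic conditions; the fluoride is chosen because an ortho-MOM-oxy benzoyl chloride is prone to cyclise and because its fluoride becomes the desilylating agent of step 11.

Step 11
Reactants: 13 silyl ether; 23 aroyl fluoride
Product: 27 keto ester (rac-allyl 5,7-bis(methoxymethoxy)-3-[5-(methoxymethoxy)-2,2-dimethyl-2H-chromen-6-yl]-4-oxochromane-3-carboxylate), via potassium enolate 24 (not isolated), via C-acylated silyl ether 25 (not isolated), via potassium alkoxide 26 (not isolated)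
Conditions: KN(SiMe3)2 (1.0 equiv), THF, –78 °C; then 23 (1.0 equiv), –78 °C; then 18-crown-6 (1.1 equiv), –78 °C → rt
Reagents that add atoms: aroyl fluoride 23, O=C(F)c1c(F)cc(OCOC)cc1OCOC
Why: Proposed new method: potassium enolate 24 should be C-acylated by the small, hard aroyl fluoride 23 (addition–elimination, C- over O-acylation as is usual for ester enolates), forming the C3–C4 bond and the fully substituted C3 of 25, and the KF released in this event, made soluble by 18-crown-6, should cleave the O–SiEt3 bond to alkoxide 26, which closes ring C by intramolecular SNAr at C8a and so forms the O1–C8a bond, giving back fluoride. The closest known reaction types are the Grohe–Heitzer cycloaracylation (C-aroylation by a 2-halobenzoyl halide followed by SNAr ring closure, used for 4-quinolones and chromones) and the fluoride-triggered SNAr etherification of aryl fluorides with silyl ethers; new is their relay through the fluoride of the acyl fluoride at an sp3, fully substituted C3. Ring C closes in a six-membered (6-exo-trig) Meisenheimer addition–elimination in which O1 attacks C8a, which is ortho to the new C4 ketone and meta to both MOM ethers. The new stereocentre C3 is formed racemic without control, which is intended because step 12 erases and resets it. The step needs O1 to stay silent until C3–C4 is made, which the silyl ether secures, and it needs ring closure to win over loss of formaldehyde from 26 by retro-aldol cleavage, which is reversible while the SNAr is not, so the equilibrium should drain toward 27. One equivalent of base suffices and the mixture ends with KF only, so the non-enolisable β-keto ester is not exposed to amide or excess alkoxide.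

Step 12
Reactants: 27 keto ester
Product: 29 protected isoflavanone ((3R)-5,7-bis(methoxymethoxy)-3-[5-(methoxymethoxy)-2,2-dimethyl-2H-chromen-6-yl]chroman-4-one), via palladium enolate 28 (not isolated)
Conditions: Pd2(dba)3 (5 mol%), (S)-(CF3)3-t-BuPHOX (12.5 mol%), Meldrum's acid (2.5 equiv), THF, 5 °C → rt
Reagents that add atoms: none
Why: Palladium-catalysed decarboxylative asymmetric protonation (Tsuji–Trost ionisation of the allyl ester, decarboxylation to the prochiral enolate 28, protonation by Meldrum's acid inside the chiral Pd–phosphinooxazoline environment, the acid also capturing the allyl group); both enantiomers of 27 pass through the same enolate, so the racemate should be funnelled into the (3R)-ketone, and the neutral medium should not epimerise the product.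

Step 13
Reactants: 29 protected isoflavanone
Product: 30 target ((3R)-5,7-dihydroxy-3-(5-hydroxy-2,2-dimethyl-2H-chromen-6-yl)chroman-4-one)
Conditions: ZnBr2, n-PrSH, CH2Cl2, 0 °C, short reaction time; pH 7 buffer
Reagents that add atoms: none
Why: Lewis acid/thiol acetal exchange removes the three aryl MOM ethers quickly at 0 °C under non-basic, aprotic conditions, which should leave the base-labile C3–H stereocentre and the chromene untouched.

## Compound list

1 | 2,4-dihydroxybenzaldehyde | O=Cc1ccc(O)cc1O | starting material
2 | 3-methylbut-2-enal (prenal) | CC(C)=CC=O | starting material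
3 | ortho-quinone methide, 2-hydroxy-3-(3-methylbut-2-enylidene)-4-oxocyclohexa-1,5-diene-1-carbaldehyde (alkene geometry undefined) | O=CC1=C(O)C(=CC=C(C)C)C(=O)C=C1 | intermediate (not isolated)
4 | 5-hydroxy-2,2-dimethyl-2H-chromene-6-carbaldehyde | CC1(C)C=Cc2c(O1)ccc(C=O)c2O | intermediate
5 | chloromethyl methyl ether | COCCl | starting material
6 | 5-(methoxymethoxy)-2,2-dimethyl-2H-chromene-6-carbaldehyde | CC1(C)C=Cc2c(O1)ccc(C=O)c2OCOC | intermediate
7 | glycine allyl ester p-toluenesulfonate | C=CCOC(=O)C[NH3+].Cc1ccc(cc1)S(=O)(=O)[O-] | starting material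
8 | sodium nitrite | [Na+].[O-]N=O | starting material
9 | allyl diazoacetate | C=CCOC(=O)C=[N+]=[N-] | intermediate
10 | allyl (Z)-3-hydroxy-2-[5-(methoxymethoxy)-2,2-dimethyl-2H-chromen-6-yl]prop-2-enoate | C=CCOC(=O)/C(=C\O)c1ccc2OC(C)(C)C=Cc2c1OCOC | intermediate
11 | rac-allyl 3-hydroxy-2-[5-(methoxymethoxy)-2,2-dimethyl-2H-chromen-6-yl]propanoate | C=CCOC(=O)C(CO)c1ccc2OC(C)(C)C=Cc2c1OCOC | intermediate
12 | chlorotriethylsilane | CC[Si](Cl)(CC)CC | starting material
13 | rac-allyl 2-[5-(methoxymethoxy)-2,2-dimethyl-2H-chromen-6-yl]-3-(triethylsilyloxy)propanoate | C=CCOC(=O)C(CO[Si](CC)(CC)CC)c1ccc2OC(C)(C)C=Cc2c1OCOC | intermediate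
14 | 5-fluorobenzene-1,3-diol | Oc1cc(O)cc(F)c1 | starting material
15 | N,N-dimethylformamide | CN(C)C=O | starting material
16 | water | O | starting material
17 | (2-fluoro-4,6-dihydroxybenzylidene)dimethyliminium chloride | C[N+](C)=Cc1c(F)cc(O)cc1O.[Cl-] | intermediate (not isolated)
18 | 2-fluoro-4,6-dihydroxybenzaldehyde | O=Cc1c(F)cc(O)cc1O | intermediate
19 | 2-fluoro-4,6-bis(methoxymethoxy)benzaldehyde | O=Cc1c(F)cc(OCOC)cc1OCOC | intermediate
20 | sodium chlorite | [Na+].[O-]Cl=O | starting material
21 | 2-fluoro-4,6-bis(methoxymethoxy)benzoic acid | OC(=O)c1c(F)cc(OCOC)cc1OCOC | intermediate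
22 | cyanuric fluoride | Fc1nc(F)nc(F)n1 | starting material
23 | 2-fluoro-4,6-bis(methoxymethoxy)benzoyl fluoride | O=C(F)c1c(F)cc(OCOC)cc1OCOC | intermediate
24 | potassium enolate of 13 (geometry undefined) | C=CCOC([O-])=C(CO[Si](CC)(CC)CC)c1ccc2OC(C)(C)C=Cc2c1OCOC.[K+] | intermediate (not isolated)
25 | rac-allyl 2-[2-fluoro-4,6-bis(methoxymethoxy)benzoyl]-2-[5-(methoxymethoxy)-2,2-dimethyl-2H-chromen-6-yl]-3-(triethylsilyloxy)propanoate | C=CCOC(=O)C(CO[Si](CC)(CC)CC)(C(=O)c1c(F)cc(OCOC)cc1OCOC)c1ccc2OC(C)(C)C=Cc2c1OCOC | intermediate (not isolated)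
26 | potassium alkoxide from 25 after loss of the silyl group | C=CCOC(=O)C(C[O-])(C(=O)c1c(F)cc(OCOC)cc1OCOC)c1ccc2OC(C)(C)C=Cc2c1OCOC.[K+] | intermediate (not isolated)
27 | rac-allyl 5,7-bis(methoxymethoxy)-3-[5-(methoxymethoxy)-2,2-dimethyl-2H-chromen-6-yl]-4-oxochromane-3-carboxylate | C=CCOC(=O)C1(COc2cc(OCOC)cc(OCOC)c2C1=O)c1ccc2OC(C)(C)C=Cc2c1OCOC | intermediate
28 | C4 enolate of the decarboxylated chromanone, ion-paired with the (η3-allyl)palladium–phosphinooxazoline cation (SMILES of the enolate anion) | [O-]C1=C(COc2cc(OCOC)cc(OCOC)c12)c1ccc2OC(C)(C)C=Cc2c1OCOC | intermediate (not isolated)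
29 | (3R)-5,7-bis(methoxymethoxy)-3-[5-(methoxymethoxy)-2,2-dimethyl-2H-chromen-6-yl]chroman-4-one | CC1(C)C=Cc2c(ccc([C@@H]3COc4cc(OCOC)cc(OCOC)c4C3=O)c2OCOC)O1 | intermediate
30 | (3R)-5,7-dihydroxy-3-(5-hydroxy-2,2-dimethyl-2H-chromen-6-yl)chroman-4-one | CC1(C)C=Cc2c(ccc([C@@H]3COc4cc(O)cc(O)c4C3=O)c2O)O1 | target

## Step count and risks

Total step count: 13. Longest linear sequence: 8 steps (1, 2, 4, 5, 6, 11, 12, 13).

Steps most likely to fail:

Step 11. The relay may break down in three ways: β-elimination of silanolate from the enolate before acylation, fluoride not turning over for the desilylation, or loss of formaldehyde by retro-aldol cleavage outpacing ring closure. The fallback separates the two bond formations and uses known chemistry. It sets out from 13 and 23. The lithium enolate of 13 (LiN(SiMe3)2, THF, –78 °C) is acylated with 23; the LiF formed is inert, so the C-acylated silyl ether 25 can be isolated. HF·pyridine in THF at 0 °C then frees the alcohol, rac-allyl 2-[2-fluoro-4,6-bis(methoxymethoxy)benzoyl]-3-hydroxy-2-[5-(methoxymethoxy)-2,2-dimethyl-2H-chromen-6-yl]propanoate F1. K2CO3 in DMF at rt closes ring C by carbonate-mediated intramolecular SNAr, and the sequence comes back to the route at 27.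

Step 12. The protonation of the hindered enolate (peri MOM ether at C5, ortho-substituted ring B) may proceed with poor facial selectivity, or C-allylation may compete. The fallback sets out from 27. Achiral decarboxylation (Pd(OAc)2, PPh3, HCO2H, Et3N, THF, rt) gives racemic 5,7-bis(methoxymethoxy)-3-[5-(methoxymethoxy)-2,2-dimethyl-2H-chromen-6-yl]chroman-4-one F2. Noyori-type asymmetric transfer hydrogenation with dynamic kinetic resolution (RuCl[(R,R)-TsDPEN](p-cymene), HCO2H/Et3N, EtOAc, 40 °C) exploits base-mediated epimerisation at C3 and should give the cis alcohol, (3R,4R)-5,7-bis(methoxymethoxy)-3-[5-(methoxymethoxy)-2,2-dimethyl-2H-chromen-6-yl]chroman-4-ol F3. Oxidation with Dess–Martin periodinane and NaHCO3 in CH2Cl2 at 0 °C returns the ketone without touching C3 and comes back to the route at 29.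

Step 13. Lewis acid-promoted enolisation may erode the configuration at C3, or the chromene may be attacked, while the three MOM ethers are removed. The fallback moves the acidic deprotection ahead of the stereocentre-setting step. It sets out from 27. Catalytic HCl in MeOH/THF at 40 °C gives the racemic triphenol, rac-allyl 5,7-dihydroxy-3-(5-hydroxy-2,2-dimethyl-2H-chromen-6-yl)-4-oxochromane-3-carboxylate F4. Silylation with t-BuMe2SiOTf and 2,6-lutidine in CH2Cl2 gives the tris-silyl ether, rac-allyl 5,7-bis(tert-butyldimethylsilyloxy)-3-[5-(tert-butyldimethylsilyloxy)-2,2-dimethyl-2H-chromen-6-yl]-4-oxochromane-3-carboxylate F5. The decarboxylative protonation under the conditions of step 12 should give (3R)-5,7-bis(tert-butyldimethylsilyloxy)-3-[5-(tert-butyldimethylsilyloxy)-2,2-dimethyl-2H-chromen-6-yl]chroman-4-one F6. KHF2 in MeOH at rt cleaves the aryl silyl ethers under mild, non-basic conditions and comes back to the route at 30.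

Further compounds
F1 | step 11 | rac-allyl 2-[2-fluoro-4,6-bis(methoxymethoxy)benzoyl]-3-hydroxy-2-[5-(methoxymethoxy)-2,2-dimethyl-2H-chromen-6-yl]propanoate | C=CCOC(=O)C(CO)(C(=O)c1c(F)cc(OCOC)cc1OCOC)c1ccc2OC(C)(C)C=Cc2c1OCOC
F2 | step 12 | racemic 5,7-bis(methoxymethoxy)-3-[5-(methoxymethoxy)-2,2-dimethyl-2H-chromen-6-yl]chroman-4-one | CC1(C)C=Cc2c(ccc(C3COc4cc(OCOC)cc(OCOC)c4C3=O)c2OCOC)O1
F3 | step 12 | (3R,4R)-5,7-bis(methoxymethoxy)-3-[5-(methoxymethoxy)-2,2-dimethyl-2H-chromen-6-yl]chroman-4-ol | CC1(C)C=Cc2c(ccc([C@@H]3COc4cc(OCOC)cc(OCOC)c4[C@@H]3O)c2OCOC)O1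
F4 | step 13 | rac-allyl 5,7-dihydroxy-3-(5-hydroxy-2,2-dimethyl-2H-chromen-6-yl)-4-oxochromane-3-carboxylate | C=CCOC(=O)C1(COc2cc(O)cc(O)c2C1=O)c1ccc2OC(C)(C)C=Cc2c1O
F5 | step 13 | rac-allyl 5,7-bis(tert-butyldimethylsilyloxy)-3-[5-(tert-butyldimethylsilyloxy)-2,2-dimethyl-2H-chromen-6-yl]-4-oxochromane-3-carboxylate | C=CCOC(=O)C1(COc2cc(O[Si](C)(C)C(C)(C)C)cc(O[Si](C)(C)C(C)(C)C)c2C1=O)c1ccc2OC(C)(C)C=Cc2c1O[Si](C)(C)C(C)(C)C
F6 | step 13 | (3R)-5,7-bis(tert-butyldimethylsilyloxy)-3-[5-(tert-butyldimethylsilyloxy)-2,2-dimethyl-2H-chromen-6-yl]chroman-4-one | CC1(C)C=Cc2c(ccc([C@@H]3COc4cc(O[Si](C)(C)C(C)(C)C)cc(O[Si](C)(C)C(C)(C)C)c4C3=O)c2O[Si](C)(C)C(C)(C)C)O1
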